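Ring B hides a symmetry: C10, with its methyl C20 and its chain carbon C1, is an isopropenyl group that C9 has arylated at the inner carbon and that has been extended at its CH2, so C5 once carried two identical isopropenyl groups. One palladium-catalysed operation on an achiral aryl bromide whose C5 methine bears both groups should close ring B through C9–C10, trap the neopentyl palladium with ethynyltrimethylsilane (C1–C2) and set C5 and C10 together. The bromide comes from a Claisen-derived Weinreb amide and a hexasubstituted arylmagnesium reagent; afterwards the silylalkyne becomes the C3 acid and ring C is unmasked through its 11,14-quinone.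

Key step: step 10

Numbering used: C10 is the quaternary carbon, C20 its methyl, C1–C3 the acid chain, C5 the adjacent CH, C4 the inner carbon of the isopropenyl group on C5, C6 the CH2, C7 the ketone, C8 and C9 the ring-C carbons on C7 and C10, and C11–C14 follow round ring C from C9 (oxygen on C11, C12 and C14, isopropyl on C13). In this numbering the target is (5S,10R): the isopropenyl group on C5 is cis to the C1 arm on ring B and trans to C20.

Assumption: the sense of induction of the bisphosphine in step 10 cannot be predicted with confidence; DTBM-SEGPHOS stands for whichever antipode delivers (3S,4R)-21, to be settled in the first run.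

Remark on the precursor: bromide is kept on C9 because selective iodine–magnesium exchange beside it makes the acylation possible and because bromide leaves divalent palladium in a polar solvent more readily than iodide. Methyl ethers are kept on C11, C12 and C14 so that ring C can be unmasked oxidatively, without acid that would attack the isopropenyl group. Compound 26 is an air-sensitive hydroquinone and is handled under argon.

Step 1
Reactants: 1 methacrolein; 2 triethyl 2-phosphonopropionate
Product: 4 ethyl (2E)-2,4-dimethylpenta-2,4-dienoate, via sodium phosphonate 3 (not isolated)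
Conditions: NaH, THF, 0 °C; then 1, 0 °C to rt
Reagents that add atoms: none
Why: Horner–Wadsworth–Emmons olefination of a non-enolisable enal by a stabilised phosphonate anion should give the conjugated dienoate, whose alkene geometry need not be controlled because step 3 converts that carbon into a methine bearing two identical groups.

Step 2
Reactants: 4 ethyl (2E)-2,4-dimethylpenta-2,4-dienoate
Product: 5 (2E)-2,4-dimethylpenta-2,4-dien-1-ol
Conditions: i-Bu2AlH (2.2 equiv), CH2Cl2, −78 to 0 °C
Reagents that add atoms: none
Why: 1,2-Reduction of the α,β-unsaturated ester to the allylic alcohol by the aluminium hydride i-Bu2AlH at low temperature, which leaves the conjugated diene untouched.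

Step 3
Reactants: 5 (2E)-2,4-dimethylpenta-2,4-dien-1-ol; 6 triethyl orthoacetate
Product: 8 ethyl 4-methyl-3-(prop-1-en-2-yl)pent-4-enoate, via ketene acetal 7 (not isolated)
Conditions: 6 (5 equiv), EtCO2H (cat.), 140 °C, EtOH distilled off
Reagents that add atoms: none
Why: Johnson–Claisen (orthoester Claisen) rearrangement: acid-catalysed exchange gives the mixed ketene acetal, whose [3,3]-sigmatropic shift across the trisubstituted alkene forms the C5–C6 bond and turns the former allylic terminus into the second isopropenyl group, so that the new methine carries two identical alkenes and is not a stereocentre.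

Step 4
Reactants: 8 ethyl 4-methyl-3-(prop-1-en-2-yl)pent-4-enoate
Product: 9 N-methoxy-N,4-dimethyl-3-(prop-1-en-2-yl)pent-4-enamide
Conditions: MeNH(OMe)·HCl (1.5 equiv), i-PrMgCl (3 equiv), THF, −20 to 0 °C
Reagents that add atoms: N,O-dimethylhydroxylamine hydrochloride, CNOC.Cl
Why: Direct conversion of an ester into a Weinreb amide by the chloromagnesium amide of N,O-dimethylhydroxylamine (acyl substitution), a reagent too weakly basic to isomerise the skipped diene at −20 °C.

Step 5
Reactants: 10 1,2,4-trimethoxybenzene; 11 acetone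
Product: 13 2-(2,3,6-trimethoxyphenyl)propan-2-ol, via aryllithium 12 (not isolated)
Conditions: n-BuLi, THF, 0 °C to rt; then 11, −78 °C to rt; then H2O
Reagents that add atoms: none
Why: Directed ortho-lithiation at the ring position flanked by two methoxy groups (the future C13), followed by 1,2-addition of the aryllithium to acetone.

Step 6
Reactants: 13 2-(2,3,6-trimethoxyphenyl)propan-2-ol
Product: 14 1,2,4-trimethoxy-3-(propan-2-yl)benzene
Conditions: Et3SiH, CF3CO2H, CH2Cl2, 0 °C to rt
Reagents that add atoms: none
Why: Ionic hydrogenation: CF3CO2H ionises the tertiary benzylic alcohol and Et3SiH transfers hydride to the cation, which gives the isopropyl group without touching the methyl ethers.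

Step 7
Reactants: 14 1,2,4-trimethoxy-3-(propan-2-yl)benzene
Product: 15 1-iodo-2,4,5-trimethoxy-3-(propan-2-yl)benzene
Conditions: N-iodosuccinimide, CF3CO2H (cat.), MeCN, rt, dark
Reagents that add atoms: N-iodosuccinimide, O=C1CCC(=O)N1I
Why: Electrophilic aromatic iodination, expected at the free position para to the C12 methoxy group and ortho to the C14 methoxy group (the future C8) in preference to the position para to the isopropyl group.

Step 8
Reactants: 15 1-iodo-2,4,5-trimethoxy-3-(propan-2-yl)benzene
Product: 17 1-bromo-2-iodo-3,5,6-trimethoxy-4-(propan-2-yl)benzene, via arylzinc chloride 16 (not isolated)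
Conditions: ZnCl2·2LiCl (1.1 equiv), lithium 2,2,6,6-tetramethylpiperidide (1.5 equiv), THF, −78 °C; then Br2, −78 to 0 °C
Reagents that add atoms: bromine, BrBr
Why: Directed deprotonative metalation of the only remaining ring C–H (future C9, acidified by the flanking iodine and methoxy group) with in situ transmetalation to zinc, which suppresses halogen migration and aryne formation, followed by electrophilic bromination of the carbon–zinc bond.

Step 9
Reactants: 17 1-bromo-2-iodo-3,5,6-trimethoxy-4-(propan-2-yl)benzene; 9 N-methoxy-N,4-dimethyl-3-(prop-1-en-2-yl)pent-4-enamide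
Product: 19 1-[2-bromo-3,4,6-trimethoxy-5-(propan-2-yl)phenyl]-4-methyl-3-(prop-1-en-2-yl)pent-4-en-1-one, via arylmagnesium chloride 18 (not isolated)
Conditions: i-PrMgCl·LiCl, THF, −40 °C; then 9, −40 to 0 °C; then 1 M HCl, 0 °C
Reagents that add atoms: none
Why: Chemoselective iodine–magnesium exchange (much faster at C–I than at C–Br) gives an ortho-bromoarylmagnesium chloride that is stable below 0 °C, and Weinreb ketone synthesis stops at the ketone because the chelated tetrahedral adduct survives until the acidic quench.

Step 10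
Reactants: 19 1-[2-bromo-3,4,6-trimethoxy-5-(propan-2-yl)phenyl]-4-methyl-3-(prop-1-en-2-yl)pent-4-en-1-one; 20 ethynyltrimethylsilane
Product: 21 (3S,4R)-5,6,8-trimethoxy-4-methyl-7-(propan-2-yl)-3-(prop-1-en-2-yl)-4-[3-(trimethylsilyl)prop-2-yn-1-yl]-3,4-dihydronaphthalen-1(2H)-one
Conditions: Pd(OAc)2 (5 mol %), DTBM-SEGPHOS (6 mol %, enantiomer as required for 21), CuI (10 mol %), i-Pr2NH (3 equiv), 20 (2 equiv, slow addition), N,N-dimethylacetamide, 80 °C
Reagents that add atoms: none
Why: Proposed new method: zerovalent palladium, generated from Pd(OAc)2 and the bisphosphine, inserts into the C9–Br bond of 19 (activated by the ortho acyl group), the arylpalladium adds syn across one isopropenyl group with C9 bonding to its inner carbon, and the resulting divalent palladium alkyl at C1, which has no β-hydrogen and cannot shift to an aryl C–H because C11 carries a methoxy group, persists until the copper acetylide CuC≡CSiMe3 formed from 20, CuI and the amine transmetalates and reductive elimination makes C1–C2. The closest known reaction types are the enantioselective domino Heck/Sonogashira cyclisation of aryl halides onto 1,1-disubstituted alkenes and the desymmetrising Heck reaction of prochiral dienes; merging them on a bis-isopropenyl methine to build a carbocycle has not been shown. Ring B closes by 6-exo-trig migratory insertion (tether C8–C7–C6–C5, new bond C9–C10). Both stereocentres arise in that one insertion from an achiral substrate: the chiral bisphosphine on palladium decides which enantiotopic isopropenyl group reacts and hence the absolute configuration at C5 and C10, while their relative configuration should be set by the substrate, because the reacting alkene must stack over the arene with C1 ending pseudo-axial, so the spectator isopropenyl on C5 points outward (pseudo-equatorial, cis to C1) and only C5–H faces the ring. The step needs group and face selectivity, secured by this conformational bias together with the ligand, and chemoselectivity for cyclisation over direct coupling of the arylpalladium with the alkyne, secured by the two ortho substituents that slow transmetalation at that stage, by the intramolecular alkene and by slow addition of 20. The cis relation is the first point to verify, by NOE between C20 and the C5 substituents or by X-ray analysis.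

Step 11
Reactants: 21 (3S,4R)-5,6,8-trimethoxy-4-methyl-7-(propan-2-yl)-3-(prop-1-en-2-yl)-4-[3-(trimethylsilyl)prop-2-yn-1-yl]-3,4-dihydronaphthalen-1(2H)-one
Product: 23 3-[(1R,2S)-5,7,8-trimethoxy-1-methyl-4-oxo-6-(propan-2-yl)-2-(prop-1-en-2-yl)-1,2,3,4-tetrahydronaphthalen-1-yl]propanoic acid, via alkenylborane 22 (not isolated)
Conditions: Cy2BH (1.3 equiv, from BH3·THF and cyclohexene), THF, 0 °C; then NaOH, H2O2, H2O, 0 °C to rt; then aq. HCl
Reagents that add atoms: hydrogen peroxide, OO
Why: Zweifel oxidation of a 1-silylalkyne: Cy2BH adds syn to the triple bond with boron on the silicon-bearing carbon faster than it attacks the hindered isopropenyl group or the electron-rich aryl ketone, and alkaline H2O2 converts the resulting 1-boryl-1-silylalkene through the acylsilane into the carboxylic acid without affecting C5 or C10.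

Step 12
Reactants: 23 3-[(1R,2S)-5,7,8-trimethoxy-1-methyl-4-oxo-6-(propan-2-yl)-2-(prop-1-en-2-yl)-1,2,3,4-tetrahydronaphthalen-1-yl]propanoic acid
Product: 24 3-[(1R,2S)-7-methoxy-1-methyl-4,5,8-trioxo-6-(propan-2-yl)-2-(prop-1-en-2-yl)-1,2,3,4,5,8-hexahydronaphthalen-1-yl]propanoic acid
Conditions: (NH4)2Ce(NO3)6 (2.5 equiv), MeCN/H2O, 0 °C
Reagents that add atoms: water, O
Why: Oxidative demethylation of the para-related C11 and C14 methyl ethers by tetravalent cerium (quinone synthesis from a 1,4-dimethoxyarene), which should give the 11,14-quinone with the C12 methoxy group retained and is fast enough at 0 °C to spare the isopropenyl group.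

Step 13
Reactants: 24 3-[(1R,2S)-7-methoxy-1-methyl-4,5,8-trioxo-6-(propan-2-yl)-2-(prop-1-en-2-yl)-1,2,3,4,5,8-hexahydronaphthalen-1-yl]propanoic acid
Product: 25 3-[(1R,2S)-7-hydroxy-1-methyl-4,5,8-trioxo-6-(propan-2-yl)-2-(prop-1-en-2-yl)-1,2,3,4,5,8-hexahydronaphthalen-1-yl]propanoic acid
Conditions: LiOH (3 equiv), THF/H2O, 0 °C to rt, argon; then aq. HCl
Reagents that add atoms: lithium hydroxide, [Li+].[OH-]
Why: Hydrolysis of the vinylogous ester at C12 by conjugate addition–elimination of hydroxide on the methoxyquinone, driven by formation of the delocalised hydroxyquinone anion; C5 is β to the ketone and C10 is quaternary, so neither can epimerise in base.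

Step 14
Reactants: 25 3-[(1R,2S)-7-hydroxy-1-methyl-4,5,8-trioxo-6-(propan-2-yl)-2-(prop-1-en-2-yl)-1,2,3,4,5,8-hexahydronaphthalen-1-yl]propanoic acid
Product: 26 3-[(1R,2S)-5,7,8-trihydroxy-1-methyl-4-oxo-6-(propan-2-yl)-2-(prop-1-en-2-yl)-1,2,3,4-tetrahydronaphthalen-1-yl]propanoic acid
Conditions: Na2S2O4, EtOAc/H2O (degassed), rt, argon
Reagents that add atoms: none
Why: Two-electron reduction of the quinone to the hydroquinone by dithionite, which does not reduce the C7 ketone, the isopropenyl group or the acid and so should deliver the 11,12,14-triol with the configuration fixed in step 10.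

Compound list
1 | methacrolein (2-methylprop-2-enal) | C=C(C)C=O | starting material
2 | triethyl 2-phosphonopropionate | CCOC(=O)C(C)P(=O)(OCC)OCC | starting material
3 | sodium salt of the carbanion of 2 (sodium phosphonate) | CCOC(=O)[C-](C)P(=O)(OCC)OCC.[Na+] | intermediate
4 | ethyl (2E)-2,4-dimethylpenta-2,4-dienoate | CCOC(=O)/C(C)=C/C(C)=C | intermediate
5 | (2E)-2,4-dimethylpenta-2,4-dien-1-ol | OC/C(C)=C/C(C)=C | intermediate
6 | triethyl orthoacetate | CC(OCC)(OCC)OCC | starting material
7 | 1-ethoxy-1-{[(2E)-2,4-dimethylpenta-2,4-dien-1-yl]oxy}ethene (ketene acetal) | C=C(OCC)OC/C(C)=C/C(C)=C | intermediate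
8 | ethyl 4-methyl-3-(prop-1-en-2-yl)pent-4-enoate | CCOC(=O)CC(C(C)=C)C(C)=C | intermediate
9 | N-methoxy-N,4-dimethyl-3-(prop-1-en-2-yl)pent-4-enamide | CON(C)C(=O)CC(C(C)=C)C(C)=C | intermediate
10 | 1,2,4-trimethoxybenzene | COc1ccc(OC)c(OC)c1 | starting material
11 | acetone | CC(C)=O | starting material
12 | (2,3,6-trimethoxyphenyl)lithium | COc1ccc(OC)c([Li])c1OC | intermediate
13 | 2-(2,3,6-trimethoxyphenyl)propan-2-ol | COc1ccc(OC)c(C(C)(C)O)c1OC | intermediate
14 | 1,2,4-trimethoxy-3-(propan-2-yl)benzene | COc1ccc(OC)c(C(C)C)c1OC | intermediate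
15 | 1-iodo-2,4,5-trimethoxy-3-(propan-2-yl)benzene | COc1cc(I)c(OC)c(C(C)C)c1OC | intermediate
16 | [2-iodo-3,5,6-trimethoxy-4-(propan-2-yl)phenyl]zinc chloride | COc1c([Zn]Cl)c(I)c(OC)c(C(C)C)c1OC | intermediate
17 | 1-bromo-2-iodo-3,5,6-trimethoxy-4-(propan-2-yl)benzene | COc1c(Br)c(I)c(OC)c(C(C)C)c1OC | intermediate
18 | [2-bromo-3,4,6-trimethoxy-5-(propan-2-yl)phenyl]magnesium chloride | COc1c(Br)c([Mg]Cl)c(OC)c(C(C)C)c1OC | intermediate
19 | 1-[2-bromo-3,4,6-trimethoxy-5-(propan-2-yl)phenyl]-4-methyl-3-(prop-1-en-2-yl)pent-4-en-1-one (achiral) | C=C(C)C(CC(=O)c1c(Br)c(OC)c(OC)c(C(C)C)c1OC)C(C)=C | intermediate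
20 | ethynyltrimethylsilane | C#C[Si](C)(C)C | starting material
21 | (3S,4R)-5,6,8-trimethoxy-4-methyl-7-(propan-2-yl)-3-(prop-1-en-2-yl)-4-[3-(trimethylsilyl)prop-2-yn-1-yl]-3,4-dihydronaphthalen-1(2H)-one (isopropenyl cis to the propargyl arm) | C=C(C)[C@@H]1CC(=O)c2c(OC)c(C(C)C)c(OC)c(OC)c2[C@]1(C)CC#C[Si](C)(C)C | intermediate
22 | (3S,4R)-4-[(2Z)-3-(dicyclohexylboranyl)-3-(trimethylsilyl)prop-2-en-1-yl]-5,6,8-trimethoxy-4-methyl-7-(propan-2-yl)-3-(prop-1-en-2-yl)-3,4-dihydronaphthalen-1(2H)-one | C=C(C)[C@@H]1CC(=O)c2c(OC)c(C(C)C)c(OC)c(OC)c2[C@]1(C)C/C=C(\[Si](C)(C)C)B(C3CCCCC3)C4CCCCC4 | intermediate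
23 | 3-[(1R,2S)-5,7,8-trimethoxy-1-methyl-4-oxo-6-(propan-2-yl)-2-(prop-1-en-2-yl)-1,2,3,4-tetrahydronaphthalen-1-yl]propanoic acid | C=C(C)[C@@H]1CC(=O)c2c(OC)c(C(C)C)c(OC)c(OC)c2[C@]1(C)CCC(=O)O | intermediate
24 | 3-[(1R,2S)-7-methoxy-1-methyl-4,5,8-trioxo-6-(propan-2-yl)-2-(prop-1-en-2-yl)-1,2,3,4,5,8-hexahydronaphthalen-1-yl]propanoic acid | C=C(C)[C@@H]1CC(=O)C=2C(=O)C(C(C)C)=C(OC)C(=O)C2[C@]1(C)CCC(=O)O | intermediate
25 | 3-[(1R,2S)-7-hydroxy-1-methyl-4,5,8-trioxo-6-(propan-2-yl)-2-(prop-1-en-2-yl)-1,2,3,4,5,8-hexahydronaphthalen-1-yl]propanoic acid | C=C(C)[C@@H]1CC(=O)C=2C(=O)C(C(C)C)=C(O)C(=O)C2[C@]1(C)CCC(=O)O | intermediate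
26 | 3-[(1R,2S)-5,7,8-trihydroxy-1-methyl-4-oxo-6-(propan-2-yl)-2-(prop-1-en-2-yl)-1,2,3,4-tetrahydronaphthalen-1-yl]propanoic acid (CNP0198818.2) | C=C(C)[C@@H]1CC(=O)c2c(O)c(C(C)C)c(O)c(O)c2[C@]1(C)CCC(=O)O | target

Total step count: 14 steps.
Longest linear sequence: 10 steps (steps 1–4 and 9–14; the arene branch, steps 5–9 and 10–14, is equally long).

Steps most likely to fail

1. Step 10 (Proposed new method). The bisphosphine may fail to tell the two enantiotopic isopropenyl groups apart, so that enantiomeric purity erodes. Oxidative addition at the doubly ortho-substituted bromide may stall with so large a ligand, and alkynylation of the arylpalladium may outrun insertion. The fallback uses known chemistry and sets out from 19. The established racemic domino Heck/alkynylation is run with an achiral catalyst (PdCl2(PPh3)2, CuI, i-Pr2NH, N,N-dimethylacetamide, 80 °C, slow addition of 20). Because the cis relation is expected from the substrate and not from the ligand, this should give 21 as a racemate with its mirror image, (3R,4S)-5,6,8-trimethoxy-4-methyl-7-(propan-2-yl)-3-(prop-1-en-2-yl)-4-[3-(trimethylsilyl)prop-2-yn-1-yl]-3,4-dihydronaphthalen-1(2H)-one F1. Preparative chromatography on a chiral stationary phase removes F1, and the route comes back at 21.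

2. Step 9. Acyl substitution at the doubly ortho-substituted arylmagnesium may be slower than deprotonation of the amide next to its carbonyl, or than loss of MgBrCl to an aryne on warming. The fallback sets out from 9 and 17 and replaces acyl substitution by addition and oxidation. Reduction of 9 with i-Bu2AlH (THF, −78 °C) should give 4-methyl-3-(prop-1-en-2-yl)pent-4-enal F2. Reagent 18, generated from 17 as in step 9, adds to this more electrophilic partner at −40 °C to give racemic 1-[2-bromo-3,4,6-trimethoxy-5-(propan-2-yl)phenyl]-4-methyl-3-(prop-1-en-2-yl)pent-4-en-1-ol F3. Dess–Martin periodinane (NaHCO3, CH2Cl2) oxidises it, and the route comes back at 19.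

3. Step 11. The borane may hydroborate the isopropenyl group or reduce the C7 ketone in competition with the hindered silylalkyne, or the oxidation may stall at the acylsilane. The fallback sets out from 21 and avoids boranes. K2CO3 in MeOH removes silicon to give (3S,4R)-5,6,8-trimethoxy-4-methyl-7-(propan-2-yl)-3-(prop-1-en-2-yl)-4-(prop-2-yn-1-yl)-3,4-dihydronaphthalen-1(2H)-one F4. Anti-Markovnikov hydration with [CpRu(MeCN)3]PF6 and 5,5′-bis(trifluoromethyl)-2,2′-bipyridine in aqueous N-methylpyrrolidinone gives 3-[(1R,2S)-5,7,8-trimethoxy-1-methyl-4-oxo-6-(propan-2-yl)-2-(prop-1-en-2-yl)-1,2,3,4-tetrahydronaphthalen-1-yl]propanal F5. Pinnick oxidation (NaClO2, NaH2PO4, 2-methylbut-2-ene, t-BuOH/H2O) then brings the route back at 23.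

Further compounds
F1 | step 10 | (3R,4S)-5,6,8-trimethoxy-4-methyl-7-(propan-2-yl)-3-(prop-1-en-2-yl)-4-[3-(trimethylsilyl)prop-2-yn-1-yl]-3,4-dihydronaphthalen-1(2H)-one (enantiomer of 21, formed with 21 as the racemate) | C=C(C)[C@H]1CC(=O)c2c(OC)c(C(C)C)c(OC)c(OC)c2[C@@]1(C)CC#C[Si](C)(C)C
F2 | step 9 | 4-methyl-3-(prop-1-en-2-yl)pent-4-enal | O=CCC(C(C)=C)C(C)=C
F3 | step 9 | racemic 1-[2-bromo-3,4,6-trimethoxy-5-(propan-2-yl)phenyl]-4-methyl-3-(prop-1-en-2-yl)pent-4-en-1-ol | C=C(C)C(CC(O)c1c(Br)c(OC)c(OC)c(C(C)C)c1OC)C(C)=C
F4 | step 11 | (3S,4R)-5,6,8-trimethoxy-4-methyl-7-(propan-2-yl)-3-(prop-1-en-2-yl)-4-(prop-2-yn-1-yl)-3,4-dihydronaphthalen-1(2H)-one | C=C(C)[C@@H]1CC(=O)c2c(OC)c(C(C)C)c(OC)c(OC)c2[C@]1(C)CC#C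
F5 | step 11 | 3-[(1R,2S)-5,7,8-trimethoxy-1-methyl-4-oxo-6-(propan-2-yl)-2-(prop-1-en-2-yl)-1,2,3,4-tetrahydronaphthalen-1-yl]propanal | C=C(C)[C@@H]1CC(=O)c2c(OC)c(C(C)C)c(OC)c(OC)c2[C@]1(C)CCC=O
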